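**Strategy**

The chain is numbered from the angelate-bearing CH2 (C1) through carbinol C8 to the exocyclic alkene carbon C10 of lactone ring A (C11 ring alkene carbon, C12 carbinol, C13 ring CH–O). Because C8 lies between alkenyl C7 and, via C9H2, alkenyl C10, the C8–C9 pair is a vinyl unit, so the route cuts C7–C8 and C9–C10. One palladium-catalysed conjunctive coupling joins a C1–C7 alkenyl pinacol boronate, vinyllithium and the E-bromomethylene lactone, making both bonds and the C8 stereocentre as a C–B bond that is later oxidised with retention. Both fragments carry only TBS ethers.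

Key step: step 13

Remark on the chemistry: Br2 would add to the electron-rich isobutenyl alkene of the lactone before it touches an α-methylene lactone, so the bromomethylene group is made by C-formylation and deoxybromination of the enol instead.

Assumption: the ligand antipode written in step 13 is taken to give the 8S boronate; if a model coupling shows the opposite sense, the mirror-image ligand is used with no other change.

Assumption: diboronate 8 is made in one step from 6, whose commercial supply is the more certain.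

**Route**

Step 1
Reactants: 1 nerol
Product: 2 neryl TBS ether
Conditions: TBSCl, imidazole, DMF, 0 °C → rt
Reagents that add atoms: tert-butyldimethylsilyl chloride, CC(C)(C)[Si](C)(C)Cl
Why: Imidazole-promoted silylation of the primary allylic alcohol gives an ether that tolerates the peracid, carbanion, organolithium and palladium steps ahead.

Step 2
Reactants: 2 neryl TBS ether
Product: 3 racemic 6,7-epoxyneryl TBS ether
Conditions: mCPBA (1.0 equiv), CH2Cl2, −20 → 0 °C
Reagents that add atoms: 3-chloroperbenzoic acid, O=C(OO)c1cccc(Cl)c1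
Why: Prilezhaev epoxidation with one equivalent of peracid should take the more electron-rich 6,7-alkene, the 2,3-alkene being deactivated by its allylic oxygen, and the new stereocentre forms as a racemate that step 3 destroys.

Step 3
Reactants: 3 racemic 6,7-epoxyneryl TBS ether
Product: 5 (4Z)-6-(tert-butyldimethylsilyloxy)-4-methylhex-4-enal, via racemic 6,7-diol 4 (not isolated)
Conditions: H5IO6, THF/Et2O, 0 °C
Reagents that add atoms: none
Why: Periodic acid hydrolyses the epoxide to diol 4 and cleaves it at once (Malaprade glycol cleavage), releasing acetone and leaving the Z alkene and the silyl ether untouched at 0 °C.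

Step 4
Reactants: 6 bis(pinacolboryl)methane
Product: 8 1,1-bis(pinacolboryl)ethane, via lithiated diborylmethane 7 (not isolated)
Conditions: lithium 2,2,6,6-tetramethylpiperidide, THF, 0 °C; then MeI, 0 °C → rt
Reagents that add atoms: iodomethane, CI
Why: The C–H flanked by two boron atoms is deprotonated by the hindered amide without attack at boron, and the α-boryl carbanion is methylated by SN2 alkylation.

Step 5
Reactants: 5 (4Z)-6-(tert-butyldimethylsilyloxy)-4-methylhex-4-enal; 8 1,1-bis(pinacolboryl)ethane
Product: 10 fragment 1 (C1–C7 alkenyl pinacol boronate with C1 TBS ether; 2Z; boron on C7 trans to C5), via lithiated 1,1-diborylethane 9 (not isolated)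
Conditions: 8, lithium 2,2,6,6-tetramethylpiperidide, THF, 0 °C; then 5, −78 °C → rt
Reagents that add atoms: none
Why: Boron–Wittig olefination in which carbanion 9 adds to the aldehyde and syn elimination of a boron–oxygen pair forms the trisubstituted alkenyl boronate, the chain ending up trans to the retained boron because the bulky Bpin group eclipses hydrogen and not the chain in the elimination.

Step 6
Reactants: 11 2-deoxy-D-ribose
Product: 12 2-deoxy-D-ribono-1,4-lactone
Conditions: Br2, H2O, rt, dark
Reagents that add atoms: none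
Why: Bromine water oxidises the anomeric carbon of the aldose and the aldonic acid closes to the five-membered lactone, the two carbinol stereocentres (future C12 and C13) being carried over from the sugar.

Step 7
Reactants: 12 2-deoxy-D-ribono-1,4-lactone
Product: 13 3,5-bis-O-TBS-2-deoxy-D-ribono-1,4-lactone
Conditions: TBSCl (2.5 equiv), imidazole, DMF, rt
Reagents that add atoms: tert-butyldimethylsilyl chloride, CC(C)(C)[Si](C)(C)Cl
Why: Exhaustive imidazole-promoted silylation of both hydroxyl groups.

Step 8
Reactants: 13 3,5-bis-O-TBS-2-deoxy-D-ribono-1,4-lactone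
Product: 14 (4S,5R)-4-(tert-butyldimethylsilyloxy)-5-(hydroxymethyl)oxolan-2-one
Conditions: TFA/H2O/THF (1:1:4), 0 °C
Reagents that add atoms: none
Why: Acid-catalysed hydrolysis of silyl ethers is sterically governed, so the primary TBS ether should be cleaved well before the secondary one.

Step 9
Reactants: 14 (4S,5R)-4-(tert-butyldimethylsilyloxy)-5-(hydroxymethyl)oxolan-2-one
Product: 15 (2S,3S)-3-(tert-butyldimethylsilyloxy)-5-oxooxolane-2-carbaldehyde
Conditions: Dess–Martin periodinane, CH2Cl2, 0 °C → rt; used crude
Reagents that add atoms: none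
Why: Dess–Martin oxidation runs under near-neutral conditions and so should neither epimerise the α-acyloxy centre nor eliminate the β-silyloxy group.

Step 10
Reactants: 15 (2S,3S)-3-(tert-butyldimethylsilyloxy)-5-oxooxolane-2-carbaldehyde
Product: 16 (4S,5R)-4-(tert-butyldimethylsilyloxy)-5-(2-methylprop-1-en-1-yl)oxolan-2-one
Conditions: isopropyltriphenylphosphonium iodide, n-BuLi, THF, 0 °C; then 15, −78 → 0 °C
Reagents that add atoms: isopropyltriphenylphosphonium iodide, CC(C)[P+](c1ccccc1)(c1ccccc1)c1ccccc1.[I-]
Why: Wittig olefination with the non-stabilised isopropylidene ylide, whose addition to the aldehyde at −78 °C should outrun enolisation and leave the lactone carbonyl and the C13 configuration alone.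

Step 11
Reactants: 16 (4S,5R)-4-(tert-butyldimethylsilyloxy)-5-(2-methylprop-1-en-1-yl)oxolan-2-one
Product: 18 (4S,5R)-4-(tert-butyldimethylsilyloxy)-3-(hydroxymethylidene)-5-(2-methylprop-1-en-1-yl)oxolan-2-one (enol in equilibrium with its formyl tautomer), via lithium enolate 17 (not isolated)
Conditions: lithium diisopropylamide (1.2 equiv), THF, −78 °C; then ethyl formate (excess), −78 → −30 °C; then AcOH
Reagents that add atoms: ethyl formate, CCOC=O
Why: Crossed Claisen condensation (C-formylation) of the lithium enolate with the highly electrophilic formate ester at low temperature, where loss of the β-silyloxy group is slow, gives the product as a stabilised enolate that acetic acid releases.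

Step 12
Reactants: 18 (4S,5R)-4-(tert-butyldimethylsilyloxy)-3-(hydroxymethylidene)-5-(2-methylprop-1-en-1-yl)oxolan-2-one
Product: 19 fragment 2 [(3E,4S,5R)-3-(bromomethylidene)-4-(tert-butyldimethylsilyloxy)-5-(2-methylprop-1-en-1-yl)oxolan-2-one]
Conditions: Ph3PBr2 (1.1 equiv), Et3N, CH2Cl2, 0 °C → rt
Reagents that add atoms: dibromotriphenylphosphorane, BrP(Br)(c1ccccc1)(c1ccccc1)c1ccccc1
Why: Deoxybromination of a vinylogous acid by O-phosphonium activation of the enol, conjugate addition of bromide and loss of Ph3PO, a reaction type known for β-dicarbonyl enols and α-hydroxymethylene ketones, with reversible bromide addition–elimination expected to settle the alkene in the E geometry that keeps bromine away from the carbonyl oxygen.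

Step 13
Reactants: 10 fragment 1; 19 fragment 2; 20 vinyl bromide
Product: 23 C8 pinacol boronate of the full skeleton (8S; 2Z,6E; E at C10=C11; C1 and C12 TBS ethers), via vinyllithium 21 (not isolated), via lithium bis(alkenyl)borate 22 (not isolated)
Conditions: 20, t-BuLi (2.0 equiv), Et2O, −78 °C; then 10 (1.05 equiv per 21), THF, −78 → 0 °C; solvent exchange to THF; then 19 (limiting), Pd(OAc)2 (3 mol%), (Rp,Rp)-1,1′-bis(diphenylphosphino)-2,2′-bis[(S)-(dimethylamino)(phenyl)methyl]ferrocene (3.6 mol%), KOTf (2 equiv), 45 °C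
Reagents that add atoms: none
Why: Vinyllithium 21 adds to the boron of 10 to give borate 22; zerovalent palladium carrying the chiral ferrocenyl diphosphine inserts into the C10–Br bond of 19, and the divalent alkenylpalladium, freed of bromide by precipitation of KBr, binds the unsubstituted vinyl group of 22, which triggers anti 1,2-shift of the C7 alkenyl group from boron to C8 as C9 bonds to palladium, and reductive elimination then forms C9–C10 with retention of the E geometry at C10. The closest known reaction is the enantioselective palladium-catalysed conjunctive cross-coupling of bis(alkenyl)borates with alkenyl bromides and triflates to α-chiral allylic pinacol boronates, of which a β-bromo enoate is an electron-poor and so far unexplored member of the electrophile class. No ring is closed. The 8S centre is set by the ligand alone (catalyst control), since the lactone stereocentres C12 and C13 are remote from it and from the reacting carbon C10. The step needs site selectivity between the two alkenyl groups on boron, which the preference of palladium for the unhindered vinyl group over the trisubstituted C6=C7 group secures, and chemoselectivity over direct Suzuki–Miyaura transfer and over attack on the lactone, which the non-basic tetracoordinate borate and the slight excess of boronate over vinyllithium secure. The C7 group migrates with retention of its alkene geometry, so the 6E alkene of the target follows from the geometry of 10.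

Step 14
Reactants: 23 C8 pinacol boronate of the full skeleton
Product: 24 C8 alcohol (8S; C1 and C12 TBS ethers)
Conditions: Me3NO (anhydrous, 3 equiv), THF, rt → 50 °C; aqueous work-up
Reagents that add atoms: trimethylamine N-oxide, C[N+](C)(C)[O-]
Why: Amine N-oxide oxidation of the organoborane, in which Me3NO binds boron and C8 migrates from boron to oxygen with retention, uses a reagent that is neither basic nor a nucleophilic peroxide and so should spare the lactone and the alkylidene group.

Step 15
Reactants: 24 C8 alcohol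
Product: 25 C8 acetate (C1 and C12 TBS ethers)
Conditions: Ac2O, pyridine, DMAP (cat.), CH2Cl2, 0 °C → rt
Reagents that add atoms: acetic anhydride, CC(=O)OC(C)=O
Why: DMAP-catalysed acylation of the only free hydroxyl group.

Step 16
Reactants: 25 C8 acetate
Product: 26 C1 primary allylic alcohol (C8 acetate; C12 TBS ether)
Conditions: camphorsulfonic acid (0.1 equiv), MeOH/CH2Cl2 (1:1), 0 °C
Reagents that add atoms: none
Why: Acid-catalysed methanolysis removes the unhindered primary allylic TBS ether far faster than the secondary C12 ether flanked by two substituted carbons.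

Step 17
Reactants: 26 C1 primary allylic alcohol; 27 angelic acid
Product: 29 C1 angelate (C8 acetate; C12 TBS ether), via mixed anhydride 28 (not isolated)
Conditions: 27, 2,4,6-trichlorobenzoyl chloride, Et3N, toluene, rt; then 26, 60 °C (no DMAP)
Reagents that add atoms: none
Why: Yamaguchi-type esterification through mixed anhydride 28 without DMAP is the protocol known to transfer the angeloyl group without Z to E isomerisation to the tiglate.

Step 18
Reactants: 29 C1 angelate
Product: 30 CNP0201198.1
Conditions: HF·pyridine, pyridine, THF, 0 °C → rt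
Reagents that add atoms: none
Why: Buffered HF·pyridine cleaves the remaining silyl ether through the strong Si–F bond under mildly acidic conditions that should leave both esters, the lactone and the acid-sensitive allylic C13–O bond intact.

**Compound list**

1 | nerol, (2Z)-3,7-dimethylocta-2,6-dien-1-ol | CC(C)=CCC/C(C)=C\CO | starting material
2 | neryl TBS ether, tert-butyl{[(2Z)-3,7-dimethylocta-2,6-dien-1-yl]oxy}dimethylsilane | CC(C)=CCC/C(C)=C\CO[Si](C)(C)C(C)(C)C | intermediate
3 | racemic 6,7-epoxyneryl TBS ether (2Z) | CC1(C)OC1CC/C(C)=C\CO[Si](C)(C)C(C)(C)C | intermediate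
4 | racemic (6Z)-8-(tert-butyldimethylsilyloxy)-2,6-dimethyloct-6-ene-2,3-diol | CC(C)(O)C(O)CC/C(C)=C\CO[Si](C)(C)C(C)(C)C | intermediate (not isolated)
5 | (4Z)-6-(tert-butyldimethylsilyloxy)-4-methylhex-4-enal | O=CCC/C(C)=C\CO[Si](C)(C)C(C)(C)C | intermediate
6 | bis(pinacolboryl)methane, bis(4,4,5,5-tetramethyl-1,3,2-dioxaborolan-2-yl)methane | C(B1OC(C)(C)C(C)(C)O1)B1OC(C)(C)C(C)(C)O1 | starting material
7 | lithiated diborylmethane | [Li]C(B1OC(C)(C)C(C)(C)O1)B1OC(C)(C)C(C)(C)O1 | intermediate (not isolated)
8 | 1,1-bis(pinacolboryl)ethane | CC(B1OC(C)(C)C(C)(C)O1)B1OC(C)(C)C(C)(C)O1 | intermediate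
9 | lithiated 1,1-diborylethane | [Li]C(C)(B1OC(C)(C)C(C)(C)O1)B1OC(C)(C)C(C)(C)O1 | intermediate (not isolated)
10 | fragment 1, tert-butyldimethyl{[(2Z,6Z)-3-methyl-7-(4,4,5,5-tetramethyl-1,3,2-dioxaborolan-2-yl)octa-2,6-dien-1-yl]oxy}silane (boron trans to the C5 methylene) | CC(C)(C)[Si](C)(C)OC/C=C(/C)CC/C=C(\C)B1OC(C)(C)C(C)(C)O1 | intermediate
11 | 2-deoxy-D-ribose | O=CC[C@H](O)[C@H](O)CO | starting material
12 | 2-deoxy-D-ribono-1,4-lactone, (4S,5R)-4-hydroxy-5-(hydroxymethyl)oxolan-2-one | O=C1C[C@H](O)[C@@H](CO)O1 | intermediate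
13 | (4S,5R)-4-(tert-butyldimethylsilyloxy)-5-[(tert-butyldimethylsilyloxy)methyl]oxolan-2-one | O=C1C[C@H](O[Si](C)(C)C(C)(C)C)[C@@H](CO[Si](C)(C)C(C)(C)C)O1 | intermediate
14 | (4S,5R)-4-(tert-butyldimethylsilyloxy)-5-(hydroxymethyl)oxolan-2-one | O=C1C[C@H](O[Si](C)(C)C(C)(C)C)[C@@H](CO)O1 | intermediate
15 | (2S,3S)-3-(tert-butyldimethylsilyloxy)-5-oxooxolane-2-carbaldehyde | O=C1C[C@H](O[Si](C)(C)C(C)(C)C)[C@@H](C=O)O1 | intermediate
16 | (4S,5R)-4-(tert-butyldimethylsilyloxy)-5-(2-methylprop-1-en-1-yl)oxolan-2-one (substituents trans) | O=C1C[C@H](O[Si](C)(C)C(C)(C)C)[C@@H](C=C(C)C)O1 | intermediate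
17 | lithium enolate of 16 | [Li]OC1=C[C@H](O[Si](C)(C)C(C)(C)C)[C@@H](C=C(C)C)O1 | intermediate (not isolated)
18 | (4S,5R)-4-(tert-butyldimethylsilyloxy)-3-(hydroxymethylidene)-5-(2-methylprop-1-en-1-yl)oxolan-2-one (enol geometry not fixed; formyl tautomer in equilibrium) | OC=C1C(=O)O[C@H](C=C(C)C)[C@H]1O[Si](C)(C)C(C)(C)C | intermediate
19 | fragment 2, (3E,4S,5R)-3-(bromomethylidene)-4-(tert-butyldimethylsilyloxy)-5-(2-methylprop-1-en-1-yl)oxolan-2-one | Br/C=C1/C(=O)O[C@H](C=C(C)C)[C@H]1O[Si](C)(C)C(C)(C)C | intermediate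
20 | vinyl bromide | C=CBr | starting material
21 | vinyllithium | [Li]C=C | intermediate (not isolated)
22 | lithium bis(alkenyl)borate from 10 and 21 (vinyl and C7 alkenyl groups on the pinacolato boron) | [Li+].C=C[B-]1(OC(C)(C)C(C)(C)O1)/C(C)=C/CC/C(C)=C\CO[Si](C)(C)C(C)(C)C | intermediate (not isolated)
23 | C8 pinacol boronate of the full skeleton (8S; 2Z,6E; E exocyclic alkene; ring 4S,5R; two TBS ethers) | CC(C)(C)[Si](C)(C)OC/C=C(/C)CC/C=C(\C)[C@H](C/C=C1/C(=O)O[C@H](C=C(C)C)[C@H]1O[Si](C)(C)C(C)(C)C)B2OC(C)(C)C(C)(C)O2 | intermediate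
24 | C8 alcohol (8S; two TBS ethers) | CC(C)(C)[Si](C)(C)OC/C=C(/C)CC/C=C(\C)[C@H](C/C=C1/C(=O)O[C@H](C=C(C)C)[C@H]1O[Si](C)(C)C(C)(C)C)O | intermediate
25 | C8 acetate (8S; two TBS ethers) | CC(C)(C)[Si](C)(C)OC/C=C(/C)CC/C=C(\C)[C@H](C/C=C1/C(=O)O[C@H](C=C(C)C)[C@H]1O[Si](C)(C)C(C)(C)C)OC(C)=O | intermediate
26 | C1 alcohol (C8 acetate; C12 TBS ether) | OC/C=C(/C)CC/C=C(\C)[C@H](C/C=C1/C(=O)O[C@H](C=C(C)C)[C@H]1O[Si](C)(C)C(C)(C)C)OC(C)=O | intermediate
27 | angelic acid, (2Z)-2-methylbut-2-enoic acid | C/C=C(/C)C(=O)O | starting material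
28 | angelic 2,4,6-trichlorobenzoic anhydride | C/C=C(/C)C(=O)OC(=O)c1c(Cl)cc(Cl)cc1Cl | intermediate (not isolated)
29 | C1 angelate (C8 acetate; C12 TBS ether) | C/C=C(/C)C(=O)OC/C=C(/C)CC/C=C(\C)[C@H](C/C=C1/C(=O)O[C@H](C=C(C)C)[C@H]1O[Si](C)(C)C(C)(C)C)OC(C)=O | intermediate
30 | CNP0201198.1, (2Z,6E,8S)-8-acetoxy-10-[(3E,4S,5R)-4-hydroxy-5-(2-methylprop-1-en-1-yl)-2-oxooxolan-3-ylidene]-3,7-dimethyldeca-2,6-dien-1-yl (2Z)-2-methylbut-2-enoate | C/C=C(/C)C(=O)OC/C=C(/C)CC/C=C(\C)[C@H](C/C=C1/C(=O)O[C@H](C=C(C)C)[C@H]1O)OC(C)=O | target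

**Step count**

Total: 18 steps. Longest linear sequence: 13 steps (steps 6 to 18, from 2-deoxy-D-ribose 11 to 30).

**Steps most likely to fail**

1. Step 13. The coupling may suffer from direct transfer of an alkenyl group from boron to C10 (plain Suzuki–Miyaura coupling), from weak enantiocontrol at C8, from E/Z isomerisation of the β-palladated enoate, or from ionisation of the allylic C13–O bond by zerovalent palladium. The fallback sets out from aldehyde 5 and hydroxymethylene lactone 18 and comes back at alcohol 24. Aldehyde 5 is olefinated with 2-(triphenylphosphoranylidene)propanal (toluene, 90 °C) to (2E,6Z)-8-(tert-butyldimethylsilyloxy)-2,6-dimethylocta-2,6-dienal F1. Brown allylboration of the enal with (−)-B-allyldiisopinocampheylborane (Et2O, −78 °C, NaBO3 work-up) sets C8 by reagent control and should give (4S,5E,9Z)-11-(tert-butyldimethylsilyloxy)-5,9-dimethylundeca-1,5,9-trien-4-ol F2. Lactone 18 is converted by aqueous formaldehyde and K2CO3 (deformylative methylenation) into (4S,5R)-4-(tert-butyldimethylsilyloxy)-3-methylidene-5-(2-methylprop-1-en-1-yl)oxolan-2-one F3. Cross-metathesis of the terminal alkene of the homoallylic alcohol with the α-methylene lactone (second-generation Hoveyda–Grubbs catalyst, CH2Cl2, 40 °C) should then form the E C10=C11 alkene and give 24.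

2. Step 12. The deoxybromination may give poor E/Z control in the bromide addition–elimination, and adventitious HBr may add to the isobutenyl alkene or loosen the silyl ether. The fallback sets out from 18 and comes back at boronate 23. O-Triflation of 18 with N-phenylbis(trifluoromethanesulfonimide) and Et3N (CH2Cl2, 0 °C; a non-chelating counter-ion favours the geometry with the sulfonate anti to the carbonyl) gives (3E,4S,5R)-4-(tert-butyldimethylsilyloxy)-5-(2-methylprop-1-en-1-yl)-3-{[(trifluoromethylsulfonyl)oxy]methylidene}oxolan-2-one F4. This enol triflate replaces 19 in step 13 under the same catalyst, alkenyl triflates being the standard electrophiles of the conjunctive coupling.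

3. Step 11. The lithium enolate may lose the β-silyloxy group (elimination to a butenolide) before it is acylated, or acylation may stall. The fallback sets out from bis-silyl lactone 13 and comes back at bromide 19; it puts bromine on before the isobutenyl group exists.
- The enolate of 13 (lithium hexamethyldisilazide, THF, −78 °C) is trapped at once with dimethylmethyleneammonium iodide to the Mannich base (4S,5R)-4-(tert-butyldimethylsilyloxy)-5-[(tert-butyldimethylsilyloxy)methyl]-3-[(dimethylamino)methyl]oxolan-2-one F5.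
- MeI converts it into the trimethylammonium iodide F6, and NaHCO3 eliminates this to (4S,5R)-4-(tert-butyldimethylsilyloxy)-5-[(tert-butyldimethylsilyloxy)methyl]-3-methylideneoxolan-2-one F7.
- Br2 (CH2Cl2, 0 °C), which here meets no other alkene, gives the 3-bromo-3-(bromomethyl) lactone F8. DBU removes HBr to (3E,4S,5R)-3-(bromomethylidene)-4-(tert-butyldimethylsilyloxy)-5-[(tert-butyldimethylsilyloxy)methyl]oxolan-2-one F9, the course known for the parent α-methylene-γ-butyrolactone.
- Aqueous TFA in THF at 0 °C frees (3E,4S,5R)-3-(bromomethylidene)-4-(tert-butyldimethylsilyloxy)-5-(hydroxymethyl)oxolan-2-one F10. Dess–Martin oxidation gives (2S,3S,4E)-4-(bromomethylidene)-3-(tert-butyldimethylsilyloxy)-5-oxooxolane-2-carbaldehyde F11, and Wittig reaction with isopropylidenetriphenylphosphorane at −78 °C gives 19.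

**Further compounds**

F1 | step 13 | (2E,6Z)-8-(tert-butyldimethylsilyloxy)-2,6-dimethylocta-2,6-dienal | O=C/C(C)=C/CC/C(C)=C\CO[Si](C)(C)C(C)(C)C
F2 | step 13 | (4S,5E,9Z)-11-(tert-butyldimethylsilyloxy)-5,9-dimethylundeca-1,5,9-trien-4-ol | C=CC[C@H](O)/C(C)=C/CC/C(C)=C\CO[Si](C)(C)C(C)(C)C
F3 | step 13 | (4S,5R)-4-(tert-butyldimethylsilyloxy)-3-methylidene-5-(2-methylprop-1-en-1-yl)oxolan-2-one | C=C1C(=O)O[C@H](C=C(C)C)[C@H]1O[Si](C)(C)C(C)(C)C
F4 | step 12 | (3E,4S,5R)-4-(tert-butyldimethylsilyloxy)-5-(2-methylprop-1-en-1-yl)-3-{[(trifluoromethylsulfonyl)oxy]methylidene}oxolan-2-one | O=S(=O)(O/C=C1/C(=O)O[C@H](C=C(C)C)[C@H]1O[Si](C)(C)C(C)(C)C)C(F)(F)F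
F5 | step 11 | (4S,5R)-4-(tert-butyldimethylsilyloxy)-5-[(tert-butyldimethylsilyloxy)methyl]-3-[(dimethylamino)methyl]oxolan-2-one (epimers at C3) | CN(C)CC1C(=O)O[C@H](CO[Si](C)(C)C(C)(C)C)[C@H]1O[Si](C)(C)C(C)(C)C
F6 | step 11 | trimethylammonium iodide of F5 (epimers at C3) | C[N+](C)(C)CC1C(=O)O[C@H](CO[Si](C)(C)C(C)(C)C)[C@H]1O[Si](C)(C)C(C)(C)C.[I-]
F7 | step 11 | (4S,5R)-4-(tert-butyldimethylsilyloxy)-5-[(tert-butyldimethylsilyloxy)methyl]-3-methylideneoxolan-2-one | C=C1C(=O)O[C@H](CO[Si](C)(C)C(C)(C)C)[C@H]1O[Si](C)(C)C(C)(C)C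
F8 | step 11 | 3-bromo-3-(bromomethyl) derivative of 13 (ring stereocentres of 13 unchanged; epimers at C3) | BrCC1(Br)C(=O)O[C@H](CO[Si](C)(C)C(C)(C)C)[C@H]1O[Si](C)(C)C(C)(C)C
F9 | step 11 | (3E,4S,5R)-3-(bromomethylidene)-4-(tert-butyldimethylsilyloxy)-5-[(tert-butyldimethylsilyloxy)methyl]oxolan-2-one | Br/C=C1/C(=O)O[C@H](CO[Si](C)(C)C(C)(C)C)[C@H]1O[Si](C)(C)C(C)(C)C
F10 | step 11 | (3E,4S,5R)-3-(bromomethylidene)-4-(tert-butyldimethylsilyloxy)-5-(hydroxymethyl)oxolan-2-one | Br/C=C1/C(=O)O[C@H](CO)[C@H]1O[Si](C)(C)C(C)(C)C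
F11 | step 11 | (2S,3S,4E)-4-(bromomethylidene)-3-(tert-butyldimethylsilyloxy)-5-oxooxolane-2-carbaldehyde | Br/C=C1/C(=O)O[C@H](C=O)[C@H]1O[Si](C)(C)C(C)(C)C
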